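All runs stem from a simulated flask for substances that don't exist, noise included.

The trap at this bench is to count the Q I charged, when the readings follow the part still free.

| flask | D | Q | remark | time |
|---|---|---|---|---|
| winter | 0.80 M | 0.19 M (in portions, 3) | run made earlier; portions every 15 h |  |
| dawn | 0.80 M | 0.55 M (in portions, 3) | run made earlier; portions every 15 h |  |
| spring | 0.80 M | 1.3 M (in portions, 3) | run made earlier; portions every 15 h |  |
| summer | 0.91 M | 0.76 M (in portions, 3) | run made earlier; portions every 15 h |  |
| east | 0.40 M | 0.250 M (in portions, 3) | the portions of Q follow each other after 25 h, the first at the start | 4.0 d |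
| north | 2.5 M | 1.20 M (in portions, 3) | the portions of Q follow each other after 15 h, the first at the start | 4.0 d |
| south-east | 0.80 M | 0.760 M (in portions, 3) | the portions of Q follow each other after 15 h, the first at the start | 4.0 d |
| south | 1.2 M | 1.20 M (in portions, 3) | the portions of Q follow each other after 15 h, the first at the start | 4.0 d |

| run | time / d | L / % | D / % |
|---|---|---|---|
| winter | 0.833 | 4.6 | 87.6 |
| winter | 1.67 | 9.2 | 81.0 |
| winter | 2.50 | 11.6 | 78.7 |
| winter | 3.00 | 10.6 | 78.9 |
| winter | 4.00 | 9.5 | 77.2 |
| dawn | 0.333 | 5.5 | 86.6 |
| dawn | 1.04 | 15.9 | 75.3 |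
| dawn | 1.67 | 24.0 | 64.3 |
| dawn | 3.00 | 27.8 | 58.2 |
| dawn | 4.00 | 25.8 | 57.7 |
| spring | 0.833 | 28.3 | 62.5 |
| spring | 1.67 | 47.1 | 41.7 |
| spring | 2.50 | 50.1 | 34.6 |
| spring | 3.00 | 48.9 | 33.6 |
| spring | 4.00 | 46.8 | 32.8 |
| summer | 0.333 | 8.3 | 85.0 |
| summer | 1.04 | 19.8 | 70.6 |
| summer | 1.67 | 31.6 | 58.2 |
| summer | 3.00 | 33.6 | 50.8 |
| summer | 4.00 | 32.2 | 51.2 |

(readings scatter by 0.5 percentage points)

1. the flasks put in order of amount of L, in percent of the D charged, best first, at 4.0 d (east / north / south-east / south)
2. the amount of L, in percent of the D charged of the flask you put first, at 4.0 d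
3. the amount of L, in percent of the D charged of the flask you put last, at 4.0 d

- in a conversion X counts as not yet reacted

Winter's first reading leaves 7.80% of the D charged in neither D nor L. I book it as X, 0.0890 of the D present, and hold that ratio. I assume that any other D gone from D and X has taken one Q, so the fraction q of Q left is one minus that gone fraction divided by the equivalents charged. In spring at 4.00 d that reads q = 60.4%, and so W = 1.82 /M, my holding quotient: the fraction in L over the fraction in D, over q, over the molar Q charge. I read it as the reaction quotient of D + Q to L. Dawn reads 1.77 /M and summer 1.76 /M, so I take control of L to have passed from rate to balance by then, a quasi-equilibrium with D and free Q that the slow loss still moves.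

For whoever takes over: with W and summer's slow loss of 12.0%, I expect L at 42.1% in south, 34.5% in south-east, 25.9% in north and 16.3% in east. Do not take a mid-run reading for the end: spring's L read 50.1% at 2.50 d and 46.8% at 4.00 d.

The forecast says south > north > south-east > east, with 42% (37% to 46%) first and 14% (11% to 17%) last; of north it says “Q is limiting at 48% of D, about 45% consumed, L ≈ 35, quite uncertain”. My order differs from it at north and south-east.

The flasks give south > south-east > north > east: south 39.8%, south-east 33.7%, north 26.3%, east 18.1%.

    D ⇌ X (K = 0.0973, k = 0.0181 /h)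
    D + Q ⇌ L (K = 1.76 /M, k = 0.0596 /M/h)
    Q + X → Z (k = 0.0855 /M/h)

North at 4.00 d holds D 56.7% and L 26.3% of the D charged, and Q 20.1% of its own charge, so its quotient stands at 1.93 /M beside my W of 1.82 /M. A neighbour of east, charged with 0.62 M of Q, reckons the same way, with the same W and slow loss, to L of 36.5%. It gives 35.8%, with D 47% and Q 68% left, a quotient of 1.81 /M.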